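**Retrosynthetic overview**

1. Locants follow labdane numbering: ring A = C1–C5 + C10, ring B = C5–C10; C4 carries the two CH2OH groups (C18, C19), C10 the methyl (C20), C8 the formyl group (C17), C9 the chain C11–C12 to the butenolide (C13–C16). The decalin intermediates are named with these locants.
2. Disconnections: C12–C13 (B-alkyl Suzuki–Miyaura coupling with 3-bromofuran-2(5H)-one), C11=C12 (Wittig), then ring B by a catalytic enantioselective Diels–Alder reaction that forms C7–C8 and C9–C10 from a ring A diene (C10=C5–C6=C7) and ethyl (E)-4-oxobut-2-enoate (C17–C8=C9–C11).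
3. Enabling feature: in ring B the segment C7H2–C8(C17)–C9(C11)–C10 carries trans-vicinal one-carbon substituents at carbonyl-derived oxidation levels next to quaternary C10. With a C5=C6 double bond, ring B is therefore a 4,5-disubstituted cyclohexene (Diels–Alder retron) whose diene lies inside ring A. C4 is not a stereocentre, so the diene is achiral and one catalyst-controlled cycloaddition sets C8, C9 and C10; C5 follows by hydrogenation anti to C20.
4. Ring order: ring A is bought (2-methylcyclohex-2-en-1-one) and turned into the diene (steps 1–5), ring B is closed in step 6, and the butenolide ring is attached intact in step 10.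

Key step: step 6

Assumption: compounds 1, 2, 6, 8, 10, 12, 16, 19 and the (S)-diarylprolinol silyl ether catalyst are taken as commercially available.

**Route**

Step 1
Reactants: 1 2-methylcyclohex-2-en-1-one; 2 benzyl chloromethyl ether
Product: 4 6,6-bis[(benzyloxy)methyl]-2-methylcyclohex-2-en-1-one, via mono(benzyloxymethyl) enone 3 (not isolated)
Conditions: LiN(iPr)2 (1.05 equiv), THF, −78 °C; 2 (1.1 equiv), −78 → −20 °C; then LiN(iPr)2 (1.2 equiv), −78 °C; 2 (1.3 equiv), −78 → 0 °C
Reagents that add atoms: benzyl chloromethyl ether (2), ClCOCc1ccccc1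
Why: Kinetic deprotonation of the enone can only occur at the α′-methylene (the other α-carbon is the alkene carbon), and the cross-conjugated lithium dienolate should be C-alkylated by the reactive α-chloro ether twice in succession (α′-alkylation of a cyclohexenone enolate), which creates the quaternary carbon that becomes C4 together with C18 and C19; the stereocentre of 3 disappears in 4.

Step 2
Reactants: 4 6,6-bis[(benzyloxy)methyl]-2-methylcyclohex-2-en-1-one
Product: 5 2,2-bis(hydroxymethyl)-6-methylcyclohexan-1-one (racemic)
Conditions: H2 (1 atm), Pd/C (10 wt%), EtOAc/MeOH, rt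
Reagents that add atoms: none
Why: Hydrogen over Pd/C should saturate the enone double bond and cleave both benzyl ethers in the same operation (catalytic hydrogenation with hydrogenolysis); the methyl-bearing stereocentre so formed is racemic and is erased again in step 4.

Step 3
Reactants: 5 2,2-bis(hydroxymethyl)-6-methylcyclohexan-1-one; 6 2,2-dimethoxypropane
Product: 7 3,3,8-trimethyl-2,4-dioxaspiro[5.5]undecan-7-one (racemic)
Conditions: 6 (3 equiv), pyridinium p-toluenesulfonate (5 mol%), acetone, rt
Reagents that add atoms: 2,2-dimethoxypropane (6), COC(C)(C)OC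
Why: Acid-catalysed ketal exchange ties the two primary hydroxyl groups into a six-membered isopropylidene ketal (acetonide formation of a 1,3-diol), a compact protecting group that should survive every step up to the final hydrolysis.

Step 4
Reactants: 7 3,3,8-trimethyl-2,4-dioxaspiro[5.5]undecan-7-one; 8 N-phenylbis(trifluoromethanesulfonimide)
Product: 9 3,3,8-trimethyl-2,4-dioxaspiro[5.5]undec-7-en-7-yl trifluoromethanesulfonate
Conditions: KN(SiMe3)2 (1.2 equiv), THF, −78 °C; 8 (1.2 equiv), −78 °C → rt
Reagents that add atoms: N-phenylbis(trifluoromethanesulfonimide) (8), O=S(=O)(N(c1ccccc1)S(=O)(=O)C(F)(F)F)C(F)(F)F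
Why: The spiro carbon has no hydrogen, so the ketone can be enolised only toward the methyl-bearing carbon, and O-sulfonylation of this potassium enolate should give the tetrasubstituted enol triflate regiospecifically (enol triflate formation).

Step 5
Reactants: 9 enol triflate; 10 tributyl(vinyl)stannane
Product: 11 7-ethenyl-3,3,8-trimethyl-2,4-dioxaspiro[5.5]undec-7-ene
Conditions: 10 (1.3 equiv), Pd(PPh3)4 (5 mol%), LiCl (3 equiv), THF, 65 °C
Reagents that add atoms: tributyl(vinyl)stannane (10), C=C[Sn](CCCC)(CCCC)CCCC
Why: Stille coupling of the hindered cyclohexenyl triflate with the vinylstannane, with LiCl assisting transmetalation at zerovalent palladium, should deliver the 2-vinylcyclohexene diene (cross-coupling of an enol triflate with a vinyltin reagent, precedented for 2,6,6-trisubstituted cyclohexenyl triflates).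

Step 6
Reactants: 11 7-ethenyl-3,3,8-trimethyl-2,4-dioxaspiro[5.5]undec-7-ene; 12 ethyl (E)-4-oxobut-2-enoate
Product: 14 18,19-acetonide of ethyl 9-formyl-4,4-bis(hydroxymethyl)-10-methyl-Δ5-octalin-8-carboxylate (9-CHO cis and 8-CO2Et trans to the C10 methyl), via iminium ion 13 (not isolated)
Conditions: 11 (1.5 equiv), 12 (1.0 equiv), (S)-2-{bis[3,5-bis(trifluoromethyl)phenyl](trimethylsilyloxy)methyl}pyrrolidine (20 mol%), CF3CO2H (20 mol%), toluene, 0 °C → rt; aqueous work-up
Reagents that add atoms: ethyl (E)-4-oxobut-2-enoate (12), CCOC(=O)/C=C/C=O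
Why: Aldehyde 12 condenses reversibly with the amine salt to the (E)-iminium ion 13, whose lowered LUMO has its largest coefficient at C8 (β to the iminium); diene 11 should add across C8=C9 in an asynchronous, concerted [4+2] cycloaddition (bond C7–C8 leading, bond C9–C10 following), and hydrolysis of the adduct iminium releases 14 and the catalyst. The closest known reaction type is the diarylprolinol silyl ether salt-catalysed, exo-selective enantioselective Diels–Alder reaction of α,β-unsaturated aldehydes (iminium catalysis), and 2-vinylcyclohexenes flanked by a quaternary carbon are established Diels–Alder dienes. Ring B is closed as the six-membered ring of an intermolecular [4+2] cycloaddition in which both new σ-bonds (C7–C8 and C9–C10) form suprafacially on each partner. The absolute configuration of C8 and C9 is set by the catalyst, whose diaryl(silyloxy)methyl group shields one face of the s-trans (E)-iminium so that the diene bonds to the opposite face, and their trans relationship is carried over from the (E)-alkene; C10 is set relative to C9 by the exo orientation of the iminium (the iminium and its bulky amine point away from ring A and the spiro C4, the ester lies endo under the unsubstituted C6–C7 end), which places C11 cis to the C20 methyl. The regioselectivity needed (C8 to C7, C9 to C10) is secured because C7 is both the least hindered and the most nucleophilic diene terminus (bonding there develops charge at the tertiary allylic C10) while C8 is the most electrophilic dienophile carbon; facial and exo selectivity rest on the catalyst bulk, and a minor diastereomer would be removed by chromatography.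

Step 7
Reactants: 14 Diels–Alder adduct
Product: 15 18,19-acetonide of ethyl 9-formyl-4,4-bis(hydroxymethyl)-10-methyl-trans-decalin-8-carboxylate (H5 trans to the C10 methyl; 9-CHO cis and 8-CO2Et trans to it)
Conditions: H2 (3 atm), Pd/C (10 wt%), EtOAc, rt
Reagents that add atoms: none
Why: Hydrogen should be delivered from the catalyst surface to the less hindered face of the trisubstituted C5=C6 bond, anti to the axial C10 methyl, which sets H5 trans to that methyl and gives the trans-decalin (heterogeneous hydrogenation of a Δ5-octalin bearing an angular methyl group).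

Step 8
Reactants: 15 trans-decalin aldehyde ester; 16 methyltriphenylphosphonium bromide
Product: 17 18,19-acetonide of ethyl 9-ethenyl-4,4-bis(hydroxymethyl)-10-methyl-trans-decalin-8-carboxylate
Conditions: 16 (2.0 equiv), KOtBu (1.9 equiv), THF, 0 °C; then 15, 0 °C → rt
Reagents that add atoms: methyltriphenylphosphonium bromide (16), C[P+](c1ccccc1)(c1ccccc1)c1ccccc1.[Br-]
Why: Wittig methylenation converts the C9 formyl group into the vinyl group C11=C12; C8 and C9 already hold their thermodynamically preferred equatorial substituents, so transient enolisation by the basic ylide should not change them.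

Step 9
Reactants: 17 vinyl ester
Product: 18 18,19-acetonide of [9-ethenyl-4,4-bis(hydroxymethyl)-10-methyl-trans-decalin-8-yl]methanol
Conditions: LiAlH4 (1.5 equiv), THF, 0 °C; aqueous work-up
Reagents that add atoms: none
Why: LiAlH4 reduces the ethyl ester to the primary alcohol C17–OH and should leave the vinyl group and the ketal untouched (hydride reduction of an ester).

Step 10
Reactants: 18 vinyl alcohol; 19 3-bromofuran-2(5H)-one
Product: 21 18,19-acetonide of 3-{2-[8-(hydroxymethyl)-4,4-bis(hydroxymethyl)-10-methyl-trans-decalin-9-yl]ethyl}furan-2(5H)-one, via alkylborane 20 (not isolated)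
Conditions: 9-BBN (2.5 equiv), THF, 0 °C → rt; then 19 (1.3 equiv), PdCl2(dppf) (5 mol%), AsPh3 (10 mol%), K3PO4 (3 equiv), DMF/H2O, rt
Reagents that add atoms: 3-bromofuran-2(5H)-one (19), BrC1=CCOC1=O
Why: 9-BBN should add boron to the terminal carbon C12 of the monosubstituted alkene (the free hydroxyl is borylated with loss of H2 and released again by the aqueous base), and the B-alkyl group is then transferred under PdCl2(dppf) catalysis to the α-bromobutenolide (B-alkyl Suzuki–Miyaura coupling), forming C12–C13 and delivering the intact butenolide.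

Step 11
Reactants: 21 butenolide alcohol
Product: 22 18,19-acetonide of the target (8-formyl compound)
Conditions: Dess–Martin periodinane (1.3 equiv), CH2Cl2, 0 °C → rt
Reagents that add atoms: none
Why: Dess–Martin periodinane should oxidise the primary alcohol to the aldehyde under neutral conditions (hypervalent iodine oxidation), and the equatorial C8 formyl group so formed is the thermodynamic epimer.

Step 12
Reactants: 22 acetonide-protected aldehyde
Product: 23 (1R,2S,4aS,8aS)-5,5-bis(hydroxymethyl)-8a-methyl-1-[2-(2-oxo-2,5-dihydrofuran-3-yl)ethyl]decahydronaphthalene-2-carbaldehyde (target)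
Conditions: AcOH/H2O (4:1), 40 °C
Reagents that add atoms: none
Why: Aqueous acetic acid should hydrolyse the isopropylidene ketal to the free 1,3-diol (acetonide hydrolysis) under conditions that neither epimerise the equatorial aldehyde nor open the butenolide.

**Compound list**

1 | 2-methylcyclohex-2-en-1-one | CC1=CCCCC1=O | starting material
2 | benzyl chloromethyl ether | ClCOCc1ccccc1 | starting material
3 | 6-[(benzyloxy)methyl]-2-methylcyclohex-2-en-1-one (racemic, not isolated) | CC1=CCCC(COCc2ccccc2)C1=O | intermediate
4 | 6,6-bis[(benzyloxy)methyl]-2-methylcyclohex-2-en-1-one | CC1=CCCC(COCc2ccccc2)(COCc2ccccc2)C1=O | intermediate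
5 | 2,2-bis(hydroxymethyl)-6-methylcyclohexan-1-one (racemic) | CC1CCCC(CO)(CO)C1=O | intermediate
6 | 2,2-dimethoxypropane | COC(C)(C)OC | starting material
7 | 3,3,8-trimethyl-2,4-dioxaspiro[5.5]undecan-7-one (racemic) | CC1CCCC2(COC(C)(C)OC2)C1=O | intermediate
8 | N-phenylbis(trifluoromethanesulfonimide) | O=S(=O)(N(c1ccccc1)S(=O)(=O)C(F)(F)F)C(F)(F)F | starting material
9 | 3,3,8-trimethyl-2,4-dioxaspiro[5.5]undec-7-en-7-yl trifluoromethanesulfonate | CC1=C(OS(=O)(=O)C(F)(F)F)C2(CCC1)COC(C)(C)OC2 | intermediate
10 | tributyl(vinyl)stannane | C=C[Sn](CCCC)(CCCC)CCCC | starting material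
11 | 7-ethenyl-3,3,8-trimethyl-2,4-dioxaspiro[5.5]undec-7-ene | CC1=C(C=C)C2(CCC1)COC(C)(C)OC2 | intermediate
12 | ethyl (E)-4-oxobut-2-enoate | CCOC(=O)/C=C/C=O | starting material
13 | (E)-iminium trifluoroacetate from 12 and the (S)-catalyst: (2S)-2-{bis[3,5-bis(trifluoromethyl)phenyl](trimethylsilyloxy)methyl}-1-[(2E)-4-ethoxy-4-oxobut-2-en-1-ylidene]pyrrolidinium trifluoroacetate (not isolated) | CCOC(=O)/C=C/C=[N+]1CCC[C@H]1C(O[Si](C)(C)C)(c1cc(cc(c1)C(F)(F)F)C(F)(F)F)c1cc(cc(c1)C(F)(F)F)C(F)(F)F.[O-]C(=O)C(F)(F)F | intermediate
14 | Diels–Alder adduct: 18,19-acetonide of ethyl 9-formyl-4,4-bis(hydroxymethyl)-10-methyl-Δ5-octalin-8-carboxylate; 9-CHO cis and 8-CO2Et trans to the C10 methyl | C[C@@]12CCCC3(COC(C)(C)OC3)C1=CC[C@H](C(=O)OCC)[C@H]2C=O | intermediate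
15 | 18,19-acetonide of ethyl 9-formyl-4,4-bis(hydroxymethyl)-10-methyl-trans-decalin-8-carboxylate; H5 trans to the C10 methyl | C[C@@]12CCCC3(COC(C)(C)OC3)[C@H]1CC[C@H](C(=O)OCC)[C@H]2C=O | intermediate
16 | methyltriphenylphosphonium bromide | C[P+](c1ccccc1)(c1ccccc1)c1ccccc1.[Br-] | starting material
17 | 18,19-acetonide of ethyl 9-ethenyl-4,4-bis(hydroxymethyl)-10-methyl-trans-decalin-8-carboxylate | C[C@@]12CCCC3(COC(C)(C)OC3)[C@H]1CC[C@H](C(=O)OCC)[C@H]2C=C | intermediate
18 | 18,19-acetonide of [9-ethenyl-4,4-bis(hydroxymethyl)-10-methyl-trans-decalin-8-yl]methanol | C[C@@]12CCCC3(COC(C)(C)OC3)[C@H]1CC[C@H](CO)[C@H]2C=C | intermediate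
19 | 3-bromofuran-2(5H)-one | BrC1=CCOC1=O | starting material
20 | B-alkyl-9-borabicyclo[3.3.1]nonane from 18 (boron on C12; O17 as its 9-BBN borinate; not isolated) | C[C@@]12CCCC3(COC(C)(C)OC3)[C@H]1CC[C@H](COB4C5CCCC4CCC5)[C@H]2CCB4C5CCCC4CCC5 | intermediate
21 | 18,19-acetonide of 3-{2-[8-(hydroxymethyl)-4,4-bis(hydroxymethyl)-10-methyl-trans-decalin-9-yl]ethyl}furan-2(5H)-one | C[C@@]12CCCC3(COC(C)(C)OC3)[C@H]1CC[C@H](CO)[C@H]2CCC1=CCOC1=O | intermediate
22 | 18,19-acetonide of the target | C[C@@]12CCCC3(COC(C)(C)OC3)[C@H]1CC[C@H](C=O)[C@H]2CCC1=CCOC1=O | intermediate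
23 | (1R,2S,4aS,8aS)-5,5-bis(hydroxymethyl)-8a-methyl-1-[2-(2-oxo-2,5-dihydrofuran-3-yl)ethyl]decahydronaphthalene-2-carbaldehyde | C[C@@]12CCCC(CO)(CO)[C@H]1CC[C@H](C=O)[C@H]2CCC1=CCOC1=O | target

**Step count**

Total steps: 12. Longest linear sequence: 12 steps (1 → 23).

**Steps most likely to fail**

Step 6. The diene may engage iminium 13 in the endo-iminium orientation, or with poor exo/endo discrimination. This would pair the catalyst-fixed C8/C9 configuration with the wrong configuration at C10. Fallback (thermodynamic instead of kinetic control, relayed from C10): setting out from 11 and 12, the cycloaddition is run with the (R)-enantiomer of the catalyst, so that the endo-iminium adduct, the 8,9-bis-epimer of 14 F1, has the correct C10. Both epimerisable centres (C9 α to the aldehyde, C8 α to the ester) are then equilibrated with NaOEt (0.2 equiv) in EtOH at rt. The ester of F1 is syn-axial to the C10 methyl, so the equilibrium should lie on the side of the all-equatorial isomer, and the route is rejoined at 14.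

Step 10. The aqueous base may open or hydrolyse the bromobutenolide, and protodeboronation of the hindered alkylborane may outrun transmetalation. Fallback (base-free coupling of an isolated alkyl iodide), setting out from 18: silylation (t-BuMe2SiCl, imidazole, DMF) gives the tert-butyldimethylsilyl ether of 18 F2. Hydrozirconation of the vinyl group with Cp2Zr(H)Cl followed by iodinolysis (I2) gives the primary C12 iodide F3. Zinc insertion (Zn, LiCl, THF) and Negishi coupling of the resulting alkylzinc iodide with 19 (Pd(OAc)2, 2-dicyclohexylphosphino-2′,6′-dimethoxybiphenyl, THF, rt) gives the tert-butyldimethylsilyl ether of 21 F4. Desilylation (Bu4NF buffered with AcOH, THF) returns to the route at 21.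

Step 7. Hydrogen uptake at the trisubstituted alkene, which is flanked by two quaternary carbons, may be sluggish, and some addition from the methyl face would give the cis-fused isomer. Fallback (radical hydrogen-atom-transfer hydrogenation under thermodynamic control instead of surface syn-addition): setting out from 14, treatment with Mn(dpm)3 (dpm = 2,2,6,6-tetramethylheptane-3,5-dionate, 10 mol%), PhSiH3 and t-BuOOH in i-PrOH at rt adds a hydrogen atom to C6. The tertiary C5 radical is then quenched from the face anti to the C10 methyl, giving the more stable trans-decalin. The route is rejoined at 15 and no new compound is made (F0).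

Further compounds
F1 | step 6 | 8,9-bis-epimer of 14 (9-CHO trans and 8-CO2Et cis to the C10 methyl) | C[C@@]12CCCC3(COC(C)(C)OC3)C1=CC[C@@H](C(=O)OCC)[C@@H]2C=O
F2 | step 10 | tert-butyldimethylsilyl ether of 18 | C[C@@]12CCCC3(COC(C)(C)OC3)[C@H]1CC[C@H](CO[Si](C)(C)C(C)(C)C)[C@H]2C=C
F3 | step 10 | primary C12 iodide (9-(2-iodoethyl) analogue of F2) | C[C@@]12CCCC3(COC(C)(C)OC3)[C@H]1CC[C@H](CO[Si](C)(C)C(C)(C)C)[C@H]2CCI
F4 | step 10 | tert-butyldimethylsilyl ether of 21 | C[C@@]12CCCC3(COC(C)(C)OC3)[C@H]1CC[C@H](CO[Si](C)(C)C(C)(C)C)[C@H]2CCC1=CCOC1=O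
F0 | step 7 | none | none
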